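## Retrosynthetic overview

1. The acetate comes last from a silyl ether, and the quaternary ester carbon is made by methylating an ester enolate on the face anti to ring B.
2. Ring A is the only ring made and is made last, by an auxiliary-controlled endo Diels–Alder reaction of an acrylimide with a ring B 1-vinylcyclohexene. This gives the ring-fusion alkene directly and sets the ring-fusion CH.
3. The diene comes from a ring B ketone by enol triflate formation and Stille vinylation.
4. Ring B is bought as 2-methylcyclohex-2-en-1-one; its two vicinal centres come from a copper-catalysed asymmetric conjugate methylation and an enolate alkylation with a chiral C5 iodide.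
5. The iodide, carrying the side-chain stereocentre, comes from (S)-citronellol by oxidative cleavage and iododecarboxylation.

Assumption: in step 4 the (R,S,S) hand of the phosphoramidite ligand is taken to give the (3R) enolate (recalled by analogy, not verified); if the sense is opposite, the mirror-image ligand is used and nothing else changes.

## Route

Step 1
Reactants: 1 (S)-citronellol [(3S)-3,7-dimethyloct-6-en-1-ol]
Product: 2 tert-butyl{[(3S)-3,7-dimethyloct-6-en-1-yl]oxy}diphenylsilane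
Conditions: t-BuPh2SiCl, imidazole, CH2Cl2, 0 °C → rt
Reagents that add atoms: tert-butyl(chloro)diphenylsilane CC(C)(C)[Si](Cl)(c1ccccc1)c1ccccc1
Why: Imidazole-promoted O-silylation of the primary alcohol gives an ether that tolerates the oxidants, iodine, organometallic bases and Lewis acids used later, and the stereocentre (the future side-chain methyl centre) is not touched.

Step 2
Reactants: 2 tert-butyl{[(3S)-3,7-dimethyloct-6-en-1-yl]oxy}diphenylsilane
Product: 5 (4S)-6-[(tert-butyldiphenylsilyl)oxy]-4-methylhexanoic acid, via glycol 3 (not isolated), via aldehyde 4 (not isolated)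
Conditions: NaIO4 (4 equiv), KMnO4 (cat.), K2CO3, t-BuOH/H2O, rt; then acidify to pH 3
Reagents that add atoms: sodium periodate [Na+].[O-]I(=O)(=O)=O; water O
Why: Lemieux–von Rudloff oxidative cleavage (permanganate dihydroxylation, periodate glycol cleavage, aldehyde oxidation) cuts the trisubstituted alkene to the acid and acetone without affecting the silyl ether or the remote stereocentre.

Step 3
Reactants: 5 (4S)-6-[(tert-butyldiphenylsilyl)oxy]-4-methylhexanoic acid
Product: 7 tert-butyl{[(3R)-5-iodo-3-methylpentyl]oxy}diphenylsilane, via acyl hypoiodite 6 (not isolated)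
Conditions: PhI(OAc)2, I2, cyclohexane, hν (tungsten lamp), reflux
Reagents that add atoms: iodine II
Why: Radical iododecarboxylation of the Hunsdiecker type under Suárez conditions (O–I homolysis, loss of CO2, iodine capture) shortens the chain by one carbon to the primary iodide; the stereocentre is untouched and becomes R only through CIP priorities.

Step 4
Reactants: 8 2-methylcyclohex-2-en-1-one
Product: 10 {[(3R)-2,3-dimethylcyclohex-1-en-1-yl]oxy}trimethylsilane, via dimethylaluminium enolate 9 (not isolated)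
Conditions: Me3Al (1.4 equiv), Cu(O2CC4H3S) (copper thiophene-2-carboxylate, 2 mol %), (R,S,S)-phosphoramidite from (R)-BINOL and bis[(S)-1-phenylethyl]amine (4 mol %), Et2O, −30 °C; then Me3SiOTf, THF, −30 → 0 °C
Reagents that add atoms: trimethylaluminium C[Al](C)C; trimethylsilyl trifluoromethanesulfonate C[Si](C)(C)OS(=O)(=O)C(F)(F)F
Why: Copper-catalysed asymmetric conjugate addition delivers the methyl group to one face of the enone under ligand control and sets C3 as R, and O-silylation of the aluminium enolate stores the enolate regiochemistry for the next step.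

Step 5
Reactants: 10 {[(3R)-2,3-dimethylcyclohex-1-en-1-yl]oxy}trimethylsilane; 7 tert-butyl{[(3R)-5-iodo-3-methylpentyl]oxy}diphenylsilane
Product: 12 (2S,3R)-2-{(3S)-5-[(tert-butyldiphenylsilyl)oxy]-3-methylpentyl}-2,3-dimethylcyclohexan-1-one, via lithium enolate 11 (not isolated)
Conditions: MeLi (1.05 equiv), THF, 0 °C → rt; then DMPU, 7 (1.2 equiv), −78 → 0 °C
Reagents that add atoms: none
Why: Si–O cleavage by MeLi releases the regiodefined tetrasubstituted lithium enolate, whose SN2 alkylation takes place anti to the neighbouring pseudoaxial C3 methyl group, so the quaternary centre forms as 2S with the two ring methyls cis.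

Step 6
Reactants: 12 (2S,3R)-2-{(3S)-5-[(tert-butyldiphenylsilyl)oxy]-3-methylpentyl}-2,3-dimethylcyclohexan-1-one
Product: 14 (5R,6S)-6-{(3S)-5-[(tert-butyldiphenylsilyl)oxy]-3-methylpentyl}-5,6-dimethylcyclohex-1-en-1-yl trifluoromethanesulfonate, via potassium enolate 13 (not isolated)
Conditions: KN(SiMe3)2, THF, −78 °C; then PhNTf2, −78 → 0 °C
Reagents that add atoms: N-phenylbis(trifluoromethanesulfonimide) O=S(=O)(N(c1ccccc1)S(=O)(=O)C(F)(F)F)C(F)(F)F
Why: Only one alpha carbon carries hydrogen, so kinetic deprotonation and O-sulfonylation of the potassium enolate (enol triflate formation) give a single regioisomer with no stereocentre affected.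

Step 7
Reactants: 14 (5R,6S)-6-{(3S)-5-[(tert-butyldiphenylsilyl)oxy]-3-methylpentyl}-5,6-dimethylcyclohex-1-en-1-yl trifluoromethanesulfonate
Product: 15 tert-butyl({(3S)-5-[(1S,6R)-2-ethenyl-1,6-dimethylcyclohex-2-en-1-yl]-3-methylpentyl}oxy)diphenylsilane
Conditions: Bu3SnCH=CH2, Pd(PPh3)4 (5 mol %), LiCl (3 equiv), THF, reflux
Reagents that add atoms: tributyl(vinyl)stannane C=C[Sn](CCCC)(CCCC)CCCC
Why: Stille cross-coupling (oxidative addition of the vinyl triflate, chloride-assisted transmetalation, reductive elimination) installs the vinyl group and creates the 1-vinylcyclohexene diene; no stereocentre is involved.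

Step 8
Reactants: 16 (4R)-4-benzyl-1,3-oxazolidin-2-one; 17 acryloyl chloride
Product: 19 (4R)-4-benzyl-3-(prop-2-enoyl)-1,3-oxazolidin-2-one, via N-lithio oxazolidinone 18 (not isolated)
Conditions: n-BuLi (1.0 equiv), THF, −78 °C; then 17, −78 → 0 °C
Reagents that add atoms: none
Why: N-Acylation of the lithiated oxazolidinone by the acid chloride gives the Evans acrylimide dienophile; the auxiliary stereocentre is untouched.

Step 9
Reactants: 15 tert-butyl({(3S)-5-[(1S,6R)-2-ethenyl-1,6-dimethylcyclohex-2-en-1-yl]-3-methylpentyl}oxy)diphenylsilane; 19 (4R)-4-benzyl-3-(prop-2-enoyl)-1,3-oxazolidin-2-one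
Product: 20 (4R)-4-benzyl-3-{[(1S,5S,6R,8aS)-5-{(3S)-5-[(tert-butyldiphenylsilyl)oxy]-3-methylpentyl}-5,6-dimethyl-1,2,3,5,6,7,8,8a-octahydronaphthalen-1-yl]carbonyl}-1,3-oxazolidin-2-one
Conditions: 19 (1.5 equiv), Et2AlCl (1.4 equiv per 19), CH2Cl2, −78 → −40 °C
Reagents that add atoms: none
Why: In this Evans auxiliary-controlled Lewis acid Diels–Alder reaction the Et2AlCl-chelated s-cis acrylimide reacts on the face away from its benzyl group through an endo transition state with ortho regiochemistry, which forms ring A with the 4,4a-alkene in place and sets C8a as S and C1 as S, the weak preference of the diene to react anti to its pseudoaxial quaternary methyl group being matched.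

Step 10
Reactants: 20 (4R)-4-benzyl-3-{[(1S,5S,6R,8aS)-5-{(3S)-5-[(tert-butyldiphenylsilyl)oxy]-3-methylpentyl}-5,6-dimethyl-1,2,3,5,6,7,8,8a-octahydronaphthalen-1-yl]carbonyl}-1,3-oxazolidin-2-one
Product: 21 methyl (1S,5S,6R,8aS)-5-{(3S)-5-[(tert-butyldiphenylsilyl)oxy]-3-methylpentyl}-5,6-dimethyl-1,2,3,5,6,7,8,8a-octahydronaphthalene-1-carboxylate
Conditions: MeMgBr (2 equiv) added to MeOH at 0 °C (gives MeOMgBr); then 20 in CH2Cl2, 0 °C → rt
Reagents that add atoms: methanol CO
Why: Transesterification of the imide with bromomagnesium methoxide attacks the exocyclic carbonyl and releases the auxiliary; C8a is not acidic, and epimerisation at C1 would not matter because C1 is planarised in the next step.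

Step 11
Reactants: 21 methyl (1S,5S,6R,8aS)-5-{(3S)-5-[(tert-butyldiphenylsilyl)oxy]-3-methylpentyl}-5,6-dimethyl-1,2,3,5,6,7,8,8a-octahydronaphthalene-1-carboxylate
Product: 23 methyl (1S,5S,6R,8aR)-5-{(3S)-5-[(tert-butyldiphenylsilyl)oxy]-3-methylpentyl}-1,5,6-trimethyl-1,2,3,5,6,7,8,8a-octahydronaphthalene-1-carboxylate, via lithium ester enolate 22 (not isolated)
Conditions: LiN(i-Pr)2 (1.3 equiv), THF, −78 °C; then MeI, DMPU, −78 → −20 °C
Reagents that add atoms: iodomethane CI
Why: In this ester enolate alkylation the C8a–C8 bond of the conformationally locked bicycle nearly eclipses one face of the exocyclic enolate, so iodomethane enters anti to it (cis to H-8a) and the quaternary centre forms as 1S with the ester cis to C8.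

Step 12
Reactants: 23 methyl (1S,5S,6R,8aR)-5-{(3S)-5-[(tert-butyldiphenylsilyl)oxy]-3-methylpentyl}-1,5,6-trimethyl-1,2,3,5,6,7,8,8a-octahydronaphthalene-1-carboxylate
Product: 25 methyl (1S,5S,6R,8aR)-5-[(3S)-5-(acetyloxy)-3-methylpentyl]-1,5,6-trimethyl-1,2,3,5,6,7,8,8a-octahydronaphthalene-1-carboxylate (CNP0151222.1), via primary alcohol 24 (not isolated)
Conditions: Bu4NF (1.0 M in THF), THF, rt; then Ac2O, pyridine, DMAP (cat.), rt
Reagents that add atoms: acetic anhydride CC(=O)OC(C)=O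
Why: Fluoride-induced desilylation followed by DMAP-catalysed acetylation of the primary alcohol in the same flask gives the acetate; the hindered tertiary methyl ester and the trisubstituted alkene do not react and no stereocentre is touched.

## Compound list

1 | (S)-citronellol, (3S)-3,7-dimethyloct-6-en-1-ol | OCC[C@@H](C)CCC=C(C)C | starting material
2 | tert-butyl{[(3S)-3,7-dimethyloct-6-en-1-yl]oxy}diphenylsilane | CC(C)(C)[Si](c1ccccc1)(c1ccccc1)OCC[C@@H](C)CCC=C(C)C | intermediate
3 | (6S)-8-[(tert-butyldiphenylsilyl)oxy]-2,6-dimethyloctane-2,3-diol | CC(C)(C)[Si](c1ccccc1)(c1ccccc1)OCC[C@@H](C)CCC(O)C(C)(C)O | intermediate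
4 | (4S)-6-[(tert-butyldiphenylsilyl)oxy]-4-methylhexanal | CC(C)(C)[Si](c1ccccc1)(c1ccccc1)OCC[C@@H](C)CCC=O | intermediate
5 | (4S)-6-[(tert-butyldiphenylsilyl)oxy]-4-methylhexanoic acid | CC(C)(C)[Si](c1ccccc1)(c1ccccc1)OCC[C@@H](C)CCC(=O)O | intermediate
6 | (4S)-6-[(tert-butyldiphenylsilyl)oxy]-4-methylhexanoyl hypoiodite | CC(C)(C)[Si](c1ccccc1)(c1ccccc1)OCC[C@@H](C)CCC(=O)OI | intermediate
7 | tert-butyl{[(3R)-5-iodo-3-methylpentyl]oxy}diphenylsilane | CC(C)(C)[Si](c1ccccc1)(c1ccccc1)OCC[C@@H](C)CCI | intermediate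
8 | 2-methylcyclohex-2-en-1-one | CC1=CCCCC1=O | starting material
9 | dimethylaluminium (3R)-2,3-dimethylcyclohex-1-en-1-olate | C[C@@H]1CCCC(O[Al](C)C)=C1C | intermediate
10 | {[(3R)-2,3-dimethylcyclohex-1-en-1-yl]oxy}trimethylsilane | C[C@@H]1CCCC(O[Si](C)(C)C)=C1C | intermediate
11 | lithium (3R)-2,3-dimethylcyclohex-1-en-1-olate | C[C@@H]1CCCC(O[Li])=C1C | intermediate
12 | (2S,3R)-2-{(3S)-5-[(tert-butyldiphenylsilyl)oxy]-3-methylpentyl}-2,3-dimethylcyclohexan-1-one | O=C1CCC[C@@H](C)[C@]1(C)CC[C@H](C)CCO[Si](c1ccccc1)(c1ccccc1)C(C)(C)C | intermediate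
13 | potassium (5R,6S)-6-{(3S)-5-[(tert-butyldiphenylsilyl)oxy]-3-methylpentyl}-5,6-dimethylcyclohex-1-en-1-olate | [K]OC1=CCC[C@@H](C)[C@]1(C)CC[C@H](C)CCO[Si](c1ccccc1)(c1ccccc1)C(C)(C)C | intermediate
14 | (5R,6S)-6-{(3S)-5-[(tert-butyldiphenylsilyl)oxy]-3-methylpentyl}-5,6-dimethylcyclohex-1-en-1-yl trifluoromethanesulfonate | O=S(=O)(OC1=CCC[C@@H](C)[C@]1(C)CC[C@H](C)CCO[Si](c1ccccc1)(c1ccccc1)C(C)(C)C)C(F)(F)F | intermediate
15 | tert-butyl({(3S)-5-[(1S,6R)-2-ethenyl-1,6-dimethylcyclohex-2-en-1-yl]-3-methylpentyl}oxy)diphenylsilane | C=CC1=CCC[C@@H](C)[C@]1(C)CC[C@H](C)CCO[Si](c1ccccc1)(c1ccccc1)C(C)(C)C | intermediate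
16 | (4R)-4-benzyl-1,3-oxazolidin-2-one | O=C1N[C@H](Cc2ccccc2)CO1 | starting material
17 | acryloyl chloride (prop-2-enoyl chloride) | C=CC(=O)Cl | starting material
18 | lithium (4R)-4-benzyl-2-oxo-1,3-oxazolidin-3-ide | [Li]N1[C@H](Cc2ccccc2)COC1=O | intermediate
19 | (4R)-4-benzyl-3-(prop-2-enoyl)-1,3-oxazolidin-2-one | C=CC(=O)N1[C@H](Cc2ccccc2)COC1=O | intermediate
20 | (4R)-4-benzyl-3-{[(1S,5S,6R,8aS)-5-{(3S)-5-[(tert-butyldiphenylsilyl)oxy]-3-methylpentyl}-5,6-dimethyl-1,2,3,5,6,7,8,8a-octahydronaphthalen-1-yl]carbonyl}-1,3-oxazolidin-2-one | O=C([C@H]1CCC=C2[C@H]1CC[C@@H](C)[C@]2(C)CC[C@H](C)CCO[Si](c1ccccc1)(c1ccccc1)C(C)(C)C)N1[C@H](Cc2ccccc2)COC1=O | intermediate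
21 | methyl (1S,5S,6R,8aS)-5-{(3S)-5-[(tert-butyldiphenylsilyl)oxy]-3-methylpentyl}-5,6-dimethyl-1,2,3,5,6,7,8,8a-octahydronaphthalene-1-carboxylate | COC(=O)[C@H]1CCC=C2[C@H]1CC[C@@H](C)[C@]2(C)CC[C@H](C)CCO[Si](c1ccccc1)(c1ccccc1)C(C)(C)C | intermediate
22 | lithium enolate of 21 (C1 trigonal; 5S,6R,8aR), lithium methoxy[(5S,6R,8aR)-5-{(3S)-5-[(tert-butyldiphenylsilyl)oxy]-3-methylpentyl}-5,6-dimethyl-3,5,6,7,8,8a-hexahydronaphthalen-1(2H)-ylidene]methanolate | COC(O[Li])=C1CCC=C2[C@H]1CC[C@@H](C)[C@]2(C)CC[C@H](C)CCO[Si](c1ccccc1)(c1ccccc1)C(C)(C)C | intermediate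
23 | methyl (1S,5S,6R,8aR)-5-{(3S)-5-[(tert-butyldiphenylsilyl)oxy]-3-methylpentyl}-1,5,6-trimethyl-1,2,3,5,6,7,8,8a-octahydronaphthalene-1-carboxylate | COC(=O)[C@@]1(C)CCC=C2[C@H]1CC[C@@H](C)[C@]2(C)CC[C@H](C)CCO[Si](c1ccccc1)(c1ccccc1)C(C)(C)C | intermediate
24 | methyl (1S,5S,6R,8aR)-5-[(3S)-5-hydroxy-3-methylpentyl]-1,5,6-trimethyl-1,2,3,5,6,7,8,8a-octahydronaphthalene-1-carboxylate | COC(=O)[C@@]1(C)CCC=C2[C@H]1CC[C@@H](C)[C@]2(C)CC[C@H](C)CCO | intermediate
25 | methyl (1S,5S,6R,8aR)-5-[(3S)-5-(acetyloxy)-3-methylpentyl]-1,5,6-trimethyl-1,2,3,5,6,7,8,8a-octahydronaphthalene-1-carboxylate (CNP0151222.1) | COC(=O)[C@@]1(C)CCC=C2[C@H]1CC[C@@H](C)[C@]2(C)CC[C@H](C)CCOC(C)=O | target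

## Step count and risks

Total step count: 12. Longest linear sequence: 10 steps (steps 1, 2, 3, 5, 6, 7, 9, 10, 11, 12, from 1 to 25).

The three steps most likely to fail are steps 5, 7 and 9.

Step 5 asks a hindered tetrasubstituted enolate to displace an unactivated primary iodide; slow reaction, O-alkylation and enolate equilibration are the dangers. The fallback sets out from silyl enol ether 10 and iodide 7 and comes back to the route at ketone 12. It forms the quaternary centre by an aldol addition to a reactive aldehyde instead of an SN2 reaction. Iodide 7 is oxidised (Kornblum oxidation, DMSO, NaHCO3, 110 °C) to (3R)-5-[(tert-butyldiphenylsilyl)oxy]-3-methylpentanal F1. A Mukaiyama aldol addition of 10 to F1 (TiCl4, CH2Cl2, −78 °C), again anti to the ring methyl, gives (2R,3R)-2-{(3R)-5-[(tert-butyldiphenylsilyl)oxy]-1-hydroxy-3-methylpentyl}-2,3-dimethylcyclohexan-1-one F2 (both carbinol epimers; the descriptors differ from those of 12 only through CIP priorities). Acylation with PhOC(S)Cl, pyridine and DMAP gives O-{(3R)-5-[(tert-butyldiphenylsilyl)oxy]-1-[(1R,2R)-1,2-dimethyl-6-oxocyclohexyl]-3-methylpentyl} O-phenyl carbonothioate F3. Barton–McCombie deoxygenation (Bu3SnH, AIBN, toluene, 80 °C) then gives 12.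

Step 7 couples at a vinyl triflate flanked by a quaternary carbon and delivers a diene that polymerises easily. The fallback sets out from ketone 12 and comes back at diene 15. It replaces cross-coupling by 1,2-addition and dehydration. CeCl3-promoted addition of CH2=CHMgBr (THF, −78 °C) gives (2S,3R)-2-{(3S)-5-[(tert-butyldiphenylsilyl)oxy]-3-methylpentyl}-1-ethenyl-2,3-dimethylcyclohexan-1-ol F4 (both carbinol epimers). Syn-elimination with the Burgess reagent (benzene, 50 °C) can only go towards the ring CH2, because the other neighbour is quaternary, and gives 15.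

Step 9 must combine reactivity of a hindered diene with regio-, endo- and facial control; the diene's own facial bias is small (estimated at about 1 kcal/mol), so the step depends on the auxiliary. The fallback sets out from diene 15 and comes back at ester 21. It replaces the metal Lewis acid and the covalent auxiliary by iminium-ion organocatalysis with a small dienophile. Acrolein with (5R)-5-benzyl-2,2,3-trimethylimidazolidin-4-one hydrochloride (20 mol %, MeCN/H2O, 0 °C → rt) gives the endo aldehyde (1S,5S,6R,8aS)-5-{(3S)-5-[(tert-butyldiphenylsilyl)oxy]-3-methylpentyl}-5,6-dimethyl-1,2,3,5,6,7,8,8a-octahydronaphthalene-1-carbaldehyde F5. Pinnick oxidation (NaClO2, NaH2PO4, 2-methylbut-2-ene, t-BuOH/H2O) gives (1S,5S,6R,8aS)-5-{(3S)-5-[(tert-butyldiphenylsilyl)oxy]-3-methylpentyl}-5,6-dimethyl-1,2,3,5,6,7,8,8a-octahydronaphthalene-1-carboxylic acid F6. Esterification with Me3SiCHN2 (MeOH/toluene) gives 21.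

Further compounds

F1 | step 5 | (3R)-5-[(tert-butyldiphenylsilyl)oxy]-3-methylpentanal | CC(C)(C)[Si](c1ccccc1)(c1ccccc1)OCC[C@@H](C)CC=O
F2 | step 5 | (2R,3R)-2-{(3R)-5-[(tert-butyldiphenylsilyl)oxy]-1-hydroxy-3-methylpentyl}-2,3-dimethylcyclohexan-1-one | O=C1CCC[C@@H](C)[C@]1(C)C(O)C[C@H](C)CCO[Si](c1ccccc1)(c1ccccc1)C(C)(C)C
F3 | step 5 | O-{(3R)-5-[(tert-butyldiphenylsilyl)oxy]-1-[(1R,2R)-1,2-dimethyl-6-oxocyclohexyl]-3-methylpentyl} O-phenyl carbonothioate | O=C1CCC[C@@H](C)[C@]1(C)C(OC(=S)Oc1ccccc1)C[C@H](C)CCO[Si](c1ccccc1)(c1ccccc1)C(C)(C)C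
F4 | step 7 | (2S,3R)-2-{(3S)-5-[(tert-butyldiphenylsilyl)oxy]-3-methylpentyl}-1-ethenyl-2,3-dimethylcyclohexan-1-ol | C=CC1(O)CCC[C@@H](C)[C@]1(C)CC[C@H](C)CCO[Si](c1ccccc1)(c1ccccc1)C(C)(C)C
F5 | step 9 | (1S,5S,6R,8aS)-5-{(3S)-5-[(tert-butyldiphenylsilyl)oxy]-3-methylpentyl}-5,6-dimethyl-1,2,3,5,6,7,8,8a-octahydronaphthalene-1-carbaldehyde | O=C[C@H]1CCC=C2[C@H]1CC[C@@H](C)[C@]2(C)CC[C@H](C)CCO[Si](c1ccccc1)(c1ccccc1)C(C)(C)C
F6 | step 9 | (1S,5S,6R,8aS)-5-{(3S)-5-[(tert-butyldiphenylsilyl)oxy]-3-methylpentyl}-5,6-dimethyl-1,2,3,5,6,7,8,8a-octahydronaphthalene-1-carboxylic acid | OC(=O)[C@H]1CCC=C2[C@H]1CC[C@@H](C)[C@]2(C)CC[C@H](C)CCO[Si](c1ccccc1)(c1ccccc1)C(C)(C)C
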